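**Retrosynthetic overview**
1. The target comes from hydrogenolysis of deca-O-benzyl dimer 19. Its C4(upper)–C8(lower) bond comes from capture of the ring-A-stabilised C4 cation of 4-ether 16 by penta-O-benzyl-(+)-gallocatechin 18 (3,4-trans, C8-selective).
2. Ring C of the upper unit is closed at O1–C8a on the halogen-free acyclic para-alkylphenol 10: singlet-oxygen dearomatisation to a para-quinol, 6-exo oxa-Michael addition of the C2 hydroxyl, then dehydrative re-aromatisation.
3. Enabling feature: upper ring A carries only O7, which is para to C4a, and has no O5. Ring A plus C4, C3 and C2 is therefore the C6–C3 skeleton of L-tyrosine (its alpha-carbon becomes C3), and the para-quinol of that phenol turns the position meta to O7 (C8a, equivalent to C5) into an enone beta-carbon six atoms from the C2 hydroxyl.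
4. Phenol 10 comes from O-allyl-L-tyrosine (diazotisation with retention, O3 benzylation, Weinreb amide) and 3,4,5-tris(benzyloxy)phenyllithium; a Cram-chelate reduction sets C2 (anti).
5. Ring order: all aryl rings and ring C of the lower unit are bought; ring C of the upper unit is the only ring built (step 8), followed by the interflavan bond (step 12).

Key step: step 8

Remark: 5-bromopyrogallol 1, O-allyl-L-tyrosine 3 and natural (+)-gallocatechin 17 are taken as catalogue compounds; C4 of ether 16 is left stereochemically open because it becomes planar again in step 12.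

**Step 1**
Reactants: 1 5-bromobenzene-1,2,3-triol
Product: 2 1,2,3-tris(benzyloxy)-5-bromobenzene
Conditions: BnBr, K2CO3, DMF, rt to 50 °C, argon
Reagents that add atoms: benzyl bromide, BrCc1ccccc1
Why: Williamson etherification of the three phenols; the aryl bromide is inert under these conditions.

**Step 2**
Reactants: 3 O-allyl-L-tyrosine
Product: 4 (S)-3-[4-(allyloxy)phenyl]-2-hydroxypropanoic acid
Conditions: NaNO2, 1 M H2SO4/1,4-dioxane, 0 °C to rt
Reagents that add atoms: water, O
Why: Diazotisation of the alpha-amino acid proceeds with net retention (carboxylate displaces N2 to an alpha-lactone, which water opens; double inversion), so the S centre of tyrosine becomes the S carbinol that is C3 of the upper unit.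

**Step 3**
Reactants: 4 (S)-3-[4-(allyloxy)phenyl]-2-hydroxypropanoic acid
Product: 5 (S)-3-[4-(allyloxy)phenyl]-2-(benzyloxy)propanoic acid
Conditions: NaH (2.2 equiv), BnBr (1.1 equiv), THF/DMF, 0 °C to rt; 1 M HCl
Reagents that add atoms: benzyl bromide, BrCc1ccccc1
Why: Williamson O-alkylation of the alkoxide of the carboxylate–alkoxide dianion; the carboxylate makes the alpha-H non-acidic, so the S centre should be kept.

**Step 4**
Reactants: 5 (S)-3-[4-(allyloxy)phenyl]-2-(benzyloxy)propanoic acid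
Product: 6 (S)-3-[4-(allyloxy)phenyl]-2-(benzyloxy)-N-methoxy-N-methylpropanamide
Conditions: CDI, CH2Cl2, rt; then MeNHOMe·HCl, rt; aq. NaHCO3 wash
Reagents that add atoms: N,O-dimethylhydroxylamine hydrochloride, CNOC.Cl
Why: Weinreb amide formation through the acyl imidazole; an alpha-alkoxy acid has no oxazolone pathway for racemisation.

**Step 5**
Reactants: 2 1,2,3-tris(benzyloxy)-5-bromobenzene; 6 (S)-3-[4-(allyloxy)phenyl]-2-(benzyloxy)-N-methoxy-N-methylpropanamide
Product: 8 (S)-3-[4-(allyloxy)phenyl]-2-(benzyloxy)-1-[3,4,5-tris(benzyloxy)phenyl]propan-1-one, via aryllithium 7 (not isolated)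
Conditions: n-BuLi, THF, −78 °C (2 to 7); then 6, −78 to −40 °C; 0.5 M HCl, 0 °C
Reagents that add atoms: none
Why: Bromine–lithium exchange followed by Weinreb ketone synthesis; the chelated tetrahedral adduct persists until quench, which prevents over-addition and enolisation of the alpha-centre.

**Step 6**
Reactants: 8 (S)-3-[4-(allyloxy)phenyl]-2-(benzyloxy)-1-[3,4,5-tris(benzyloxy)phenyl]propan-1-one
Product: 9 (1R,2S)-3-[4-(allyloxy)phenyl]-2-(benzyloxy)-1-[3,4,5-tris(benzyloxy)phenyl]propan-1-ol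
Conditions: Zn(BH4)2, Et2O, −30 to 0 °C; aq. NH4Cl
Reagents that add atoms: none
Why: Cram-chelate reduction: zinc bridges the ketone oxygen and the alpha-benzyloxy oxygen and hydride enters from the face of the small alpha-H, which should give the anti (1R,2S) alcohol required for the 2,3-trans ring.

**Step 7**
Reactants: 9 (1R,2S)-3-[4-(allyloxy)phenyl]-2-(benzyloxy)-1-[3,4,5-tris(benzyloxy)phenyl]propan-1-ol
Product: 10 (1R,2S)-2-(benzyloxy)-3-(4-hydroxyphenyl)-1-[3,4,5-tris(benzyloxy)phenyl]propan-1-ol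
Conditions: Pd(PPh3)4 (cat.), morpholine, THF, rt
Reagents that add atoms: none
Why: Tsuji–Trost deallylation: zerovalent palladium ionises the aryl allyl ether and morpholine traps the pi-allyl complex; benzyl ethers and the benzylic alcohol are untouched.

**Step 8**
Reactants: 10 (1R,2S)-2-(benzyloxy)-3-(4-hydroxyphenyl)-1-[3,4,5-tris(benzyloxy)phenyl]propan-1-ol
Product: 14 (2R,3S)-3-(benzyloxy)-2-[3,4,5-tris(benzyloxy)phenyl]chroman-7-ol, via para-peroxyquinol 11 (not isolated), via para-quinol 12 (not isolated), via bicyclic enone 13 (not isolated)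
Conditions: Oxone (2KHSO5·KHSO4·K2SO4), NaHCO3, MeCN/H2O, rt; Me2S, 0 °C; K2CO3, rt; extraction, then TsOH·H2O (cat.), toluene, 50 °C, without purification of intermediates
Reagents that add atoms: none
Why: Proposed new method: the ring-A phenolate traps singlet oxygen (from Oxone/NaHCO3) at C4a to give para-peroxyquinol 11, Me2S reduces the O–O bond to para-quinol 12, the C2 hydroxyl adds to the enone carbon that becomes C8a to give cis-fused 13, and acid then removes the C4a hydroxyl (enolisation towards C8, ionisation of the tertiary allylic alcohol, loss of H-8a) to re-aromatise ring A as 14; the reasoning is that a para-quinol makes the arene position meta to the phenol oxygen a Michael acceptor, and the closest known reaction types are the Oxone dearomatisation of para-alkylphenols to para-quinols, the intramolecular oxa-Michael closure of para-quinols bearing hydroxyalkyl chains, and the acid-driven dehydrative re-aromatisation of conjugate adducts of para-quinols to meta-substituted phenols. Ring C is closed in a 6-exo-trig oxa-Michael mode that forms the O1–C8a bond. No lasting stereocentre is created: C2 and C3 are carried through untouched because no bond to either is broken, and the transient C4a and C8a centres of 13 vanish on aromatisation, so neither the choice between the two equivalent enone carbons nor the face of attack matters. The selectivity needed is for O1 over O3 and over ipso attack at C4a: O3 is capped as its benzyl ether so that only the C2 hydroxyl can add (a free O3 would close the faster five-membered ring), and singlet oxygen is used instead of a hypervalent-iodine oxidant because no phenoxenium ion arises that the C2 hydroxyl could trap at C4a as a spiro-ether. The oxidant is quenched before acid is added, so the product, itself a para-alkylphenol, never meets it.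

**Step 9**
Reactants: 14 (2R,3S)-3-(benzyloxy)-2-[3,4,5-tris(benzyloxy)phenyl]chroman-7-ol
Product: 15 (2R,3S)-3,7-bis(benzyloxy)-2-[3,4,5-tris(benzyloxy)phenyl]chromane
Conditions: BnBr, K2CO3, DMF, rt
Reagents that add atoms: benzyl bromide, BrCc1ccccc1
Why: Williamson etherification of the single phenol.

**Step 10**
Reactants: 15 (2R,3S)-3,7-bis(benzyloxy)-2-[3,4,5-tris(benzyloxy)phenyl]chromane
Product: 16 (2R,3S)-3,7-bis(benzyloxy)-4-(2-ethoxyethoxy)-2-[3,4,5-tris(benzyloxy)phenyl]chromane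
Conditions: DDQ, 2-ethoxyethanol, CH2Cl2, rt
Reagents that add atoms: 2-ethoxyethanol, CCOCCO
Why: DDQ benzylic C–H oxidation: hydride abstraction from C4 gives a cation stabilised by the para O7 and ortho O1 of ring A, which the alcohol traps; this is the established C4 etherification of benzylated flavan-3-ols.

**Step 11**
Reactants: 17 (+)-gallocatechin
Product: 18 (2R,3S)-5,7-bis(benzyloxy)-2-[3,4,5-tris(benzyloxy)phenyl]chroman-3-ol
Conditions: BnBr, K2CO3, DMF, 0 °C to rt, argon
Reagents that add atoms: benzyl bromide, BrCc1ccccc1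
Why: Williamson etherification of the five phenols only; the secondary 3-OH is not deprotonated by K2CO3.

**Step 12**
Reactants: 16 (2R,3S)-3,7-bis(benzyloxy)-4-(2-ethoxyethoxy)-2-[3,4,5-tris(benzyloxy)phenyl]chromane; 18 (2R,3S)-5,7-bis(benzyloxy)-2-[3,4,5-tris(benzyloxy)phenyl]chroman-3-ol (excess)
Product: 19 3,7,3',4',5'-penta-O-benzylrobinetinidol-(4alpha,8)-5,7,3',4',5'-penta-O-benzylgallocatechin
Conditions: TMSOTf (cat.), CH2Cl2, −78 to −30 °C; Et3N quench
Reagents that add atoms: none
Why: Lewis-acid ionisation of the C4 ether and Friedel–Crafts alkylation at C8 of 18 (C6 is flanked by two benzyloxy groups); attack anti to the 3-benzyloxy group of the 2,3-trans cation should set C4 as 3,4-trans (4alpha, 4S).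

**Step 13**
Reactants: 19 deca-O-benzyl dimer
Product: 20 robinetinidol-(4alpha,8)-gallocatechin
Conditions: H2 (1 atm), Pd(OH)2/C, THF/MeOH/H2O, rt
Reagents that add atoms: none
Why: Hydrogenolysis of all ten benzyl ethers under neutral conditions, which leave the interflavan bond and the four stereocentres of rings C untouched.

**Compound list**
1 | 5-bromobenzene-1,2,3-triol (5-bromopyrogallol) | Oc1cc(Br)cc(O)c1O | starting material
2 | 1,2,3-tris(benzyloxy)-5-bromobenzene | Brc1cc(OCc2ccccc2)c(OCc2ccccc2)c(OCc2ccccc2)c1 | intermediate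
3 | O-allyl-L-tyrosine, (S)-2-amino-3-[4-(allyloxy)phenyl]propanoic acid | N[C@@H](Cc1ccc(OCC=C)cc1)C(=O)O | starting material
4 | (S)-3-[4-(allyloxy)phenyl]-2-hydroxypropanoic acid | O[C@@H](Cc1ccc(OCC=C)cc1)C(=O)O | intermediate
5 | (S)-3-[4-(allyloxy)phenyl]-2-(benzyloxy)propanoic acid | C=CCOc1ccc(C[C@H](OCc2ccccc2)C(=O)O)cc1 | intermediate
6 | (S)-3-[4-(allyloxy)phenyl]-2-(benzyloxy)-N-methoxy-N-methylpropanamide | C=CCOc1ccc(C[C@H](OCc2ccccc2)C(=O)N(C)OC)cc1 | intermediate
7 | [3,4,5-tris(benzyloxy)phenyl]lithium | [Li]c1cc(OCc2ccccc2)c(OCc2ccccc2)c(OCc2ccccc2)c1 | intermediate (not isolated)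
8 | (S)-3-[4-(allyloxy)phenyl]-2-(benzyloxy)-1-[3,4,5-tris(benzyloxy)phenyl]propan-1-one | C=CCOc1ccc(C[C@H](OCc2ccccc2)C(=O)c2cc(OCc3ccccc3)c(OCc3ccccc3)c(OCc3ccccc3)c2)cc1 | intermediate
9 | (1R,2S)-3-[4-(allyloxy)phenyl]-2-(benzyloxy)-1-[3,4,5-tris(benzyloxy)phenyl]propan-1-ol | C=CCOc1ccc(C[C@H](OCc2ccccc2)[C@H](O)c2cc(OCc3ccccc3)c(OCc3ccccc3)c(OCc3ccccc3)c2)cc1 | intermediate
10 | (1R,2S)-2-(benzyloxy)-3-(4-hydroxyphenyl)-1-[3,4,5-tris(benzyloxy)phenyl]propan-1-ol | Oc1ccc(C[C@H](OCc2ccccc2)[C@H](O)c2cc(OCc3ccccc3)c(OCc3ccccc3)c(OCc3ccccc3)c2)cc1 | intermediate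
11 | 4-hydroperoxy-4-[(2S,3R)-2-(benzyloxy)-3-hydroxy-3-[3,4,5-tris(benzyloxy)phenyl]propyl]cyclohexa-2,5-dien-1-one | O=C1C=CC(OO)(C[C@H](OCc2ccccc2)[C@H](O)c2cc(OCc3ccccc3)c(OCc3ccccc3)c(OCc3ccccc3)c2)C=C1 | intermediate (not isolated)
12 | 4-hydroxy-4-[(2S,3R)-2-(benzyloxy)-3-hydroxy-3-[3,4,5-tris(benzyloxy)phenyl]propyl]cyclohexa-2,5-dien-1-one | O=C1C=CC(O)(C[C@H](OCc2ccccc2)[C@H](O)c2cc(OCc3ccccc3)c(OCc3ccccc3)c(OCc3ccccc3)c2)C=C1 | intermediate (not isolated)
13 | (2R,3S)-3-(benzyloxy)-4a-hydroxy-2-[3,4,5-tris(benzyloxy)phenyl]-2,3,4,4a,8,8a-hexahydro-7H-chromen-7-one, cis-fused, C4a/C8a configuration not defined | O=C1C=CC2(O)C[C@H](OCc3ccccc3)[C@@H](c3cc(OCc4ccccc4)c(OCc4ccccc4)c(OCc4ccccc4)c3)OC2C1 | intermediate (not isolated)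
14 | (2R,3S)-3-(benzyloxy)-2-[3,4,5-tris(benzyloxy)phenyl]chroman-7-ol | Oc1ccc2C[C@H](OCc3ccccc3)[C@@H](c3cc(OCc4ccccc4)c(OCc4ccccc4)c(OCc4ccccc4)c3)Oc2c1 | intermediate
15 | (2R,3S)-3,7-bis(benzyloxy)-2-[3,4,5-tris(benzyloxy)phenyl]chromane | C(Oc1ccc2C[C@H](OCc3ccccc3)[C@@H](c3cc(OCc4ccccc4)c(OCc4ccccc4)c(OCc4ccccc4)c3)Oc2c1)c1ccccc1 | intermediate
16 | (2R,3S)-3,7-bis(benzyloxy)-4-(2-ethoxyethoxy)-2-[3,4,5-tris(benzyloxy)phenyl]chromane, C4 configuration open | CCOCCOC1c2ccc(OCc3ccccc3)cc2O[C@H](c2cc(OCc3ccccc3)c(OCc3ccccc3)c(OCc3ccccc3)c2)[C@H]1OCc1ccccc1 | intermediate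
17 | (+)-gallocatechin, (2R,3S)-2-(3,4,5-trihydroxyphenyl)chromane-3,5,7-triol | Oc1cc(O)c2C[C@H](O)[C@@H](c3cc(O)c(O)c(O)c3)Oc2c1 | starting material
18 | (2R,3S)-5,7-bis(benzyloxy)-2-[3,4,5-tris(benzyloxy)phenyl]chroman-3-ol | O[C@H]1Cc2c(OCc3ccccc3)cc(OCc3ccccc3)cc2O[C@@H]1c1cc(OCc2ccccc2)c(OCc2ccccc2)c(OCc2ccccc2)c1 | intermediate
19 | 3,7,3',4',5'-penta-O-benzylrobinetinidol-(4alpha,8)-5,7,3',4',5'-penta-O-benzylgallocatechin | C(c1ccccc1)Oc1ccc2c(c1)O[C@H](c1cc(OCc3ccccc3)c(OCc3ccccc3)c(OCc3ccccc3)c1)[C@@H](OCc1ccccc1)[C@@H]2c1c(OCc2ccccc2)cc(OCc2ccccc2)c2c1O[C@H](c1cc(OCc3ccccc3)c(OCc3ccccc3)c(OCc3ccccc3)c1)[C@@H](O)C2 | intermediate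
20 | robinetinidol-(4alpha,8)-gallocatechin | Oc1ccc2c(c1)O[C@H](c1cc(O)c(O)c(O)c1)[C@@H](O)[C@@H]2c1c(O)cc(O)c2c1O[C@H](c1cc(O)c(O)c(O)c1)[C@@H](O)C2 | target

**Step count**
Total: 13 steps. Longest linear sequence: 11 steps (3 to 20 through steps 2–10, 12 and 13).

**Steps most likely to fail**

1. Step 8. The dienone may be diverted before the oxa-Michael closure (epoxidation of the enone by the hydroperoxide under base, alkyl migration under acid), or the dehydration of 13 may stall and revert by retro-Michael opening. The fallback forms the same O1–C8a bond by known copper-catalysed O-arylation; it sets out from 2 and returns at 15. Commercial 2-bromo-4-hydroxybenzaldehyde is benzylated (BnBr, K2CO3) to 4-(benzyloxy)-2-bromobenzaldehyde F1, reduced (NaBH4) to [4-(benzyloxy)-2-bromophenyl]methanol F2 and converted (PBr3) into 4-(benzyloxy)-2-bromo-1-(bromomethyl)benzene F3. (R)-4-Benzyloxazolidin-2-one is acylated (n-BuLi, benzyloxyacetyl chloride) to (R)-4-benzyl-3-[(benzyloxy)acetyl]oxazolidin-2-one F4. Its sodium enolate (NaN(SiMe3)2, THF, −78 °C) is alkylated with F3 (Evans alkylation; the R auxiliary should give the S centre) to the alkylated imide F5, and transamidation (MeNHOMe·HCl, AlMe3) gives the bromo Weinreb amide F6. Bromide 2 is converted with Mg into [3,4,5-tris(benzyloxy)phenyl]magnesium bromide F7, which adds to F6 to give the bromo ketone F8. Zn(BH4)2 reduction gives the anti bromo alcohol F9, and CuI, 3,4,7,8-tetramethyl-1,10-phenanthroline and Cs2CO3 in toluene at 110 °C (Ullmann-type etherification) close ring C to 15.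

2. Step 10. Hydride abstraction may be slow because ring A lacks O5, or may take place at C2 (benzylic to ring B and next to O1) instead of C4. The fallback oxidises at the free-phenol stage; it sets out from 14 and returns at 19. Ag2O in CH2Cl2 converts the para-alkylphenol into the ring-A para-quinone methide F10. The filtered solution is treated with 18 and catalytic BF3·OEt2 at low temperature, and 1,6-addition from C8 anti to the 3-benzyloxy group should give the nona-O-benzyl dimer with free O7 F11. Benzylation (BnBr, K2CO3) then gives 19.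

3. Step 12. Facial selectivity at C4 may erode (some 3,4-cis epimer), the product may be alkylated further to oligomers, or the free 3-OH of 18 may be O-alkylated. The fallback changes the donor and its activation; it sets out from 16 and returns at 19. Exchange with benzyl mercaptan (BF3·OEt2, CH2Cl2, −20 °C) gives the 4-benzylthio ether F12, which is activated by the thiophile AgBF4 (THF/CH2Cl2, −78 to 0 °C) in the presence of a near-stoichiometric amount of 18 to give 19.

**Further compounds**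
F1 | step 8 | 4-(benzyloxy)-2-bromobenzaldehyde | O=Cc1ccc(OCc2ccccc2)cc1Br
F2 | step 8 | [4-(benzyloxy)-2-bromophenyl]methanol | OCc1ccc(OCc2ccccc2)cc1Br
F3 | step 8 | 4-(benzyloxy)-2-bromo-1-(bromomethyl)benzene | BrCc1ccc(OCc2ccccc2)cc1Br
F4 | step 8 | (R)-4-benzyl-3-[(benzyloxy)acetyl]oxazolidin-2-one | O=C1OC[C@@H](Cc2ccccc2)N1C(=O)COCc1ccccc1
F5 | step 8 | (R)-4-benzyl-3-[(S)-2-(benzyloxy)-3-[4-(benzyloxy)-2-bromophenyl]propanoyl]oxazolidin-2-one | O=C1OC[C@@H](Cc2ccccc2)N1C(=O)[C@H](Cc1ccc(OCc2ccccc2)cc1Br)OCc1ccccc1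
F6 | step 8 | (S)-2-(benzyloxy)-3-[4-(benzyloxy)-2-bromophenyl]-N-methoxy-N-methylpropanamide | CON(C)C(=O)[C@H](Cc1ccc(OCc2ccccc2)cc1Br)OCc1ccccc1
F7 | step 8 | [3,4,5-tris(benzyloxy)phenyl]magnesium bromide | Br[Mg]c1cc(OCc2ccccc2)c(OCc2ccccc2)c(OCc2ccccc2)c1
F8 | step 8 | (S)-2-(benzyloxy)-3-[4-(benzyloxy)-2-bromophenyl]-1-[3,4,5-tris(benzyloxy)phenyl]propan-1-one | O=C([C@H](Cc1ccc(OCc2ccccc2)cc1Br)OCc1ccccc1)c1cc(OCc2ccccc2)c(OCc2ccccc2)c(OCc2ccccc2)c1
F9 | step 8 | (1R,2S)-2-(benzyloxy)-3-[4-(benzyloxy)-2-bromophenyl]-1-[3,4,5-tris(benzyloxy)phenyl]propan-1-ol | O[C@@H]([C@H](Cc1ccc(OCc2ccccc2)cc1Br)OCc1ccccc1)c1cc(OCc2ccccc2)c(OCc2ccccc2)c(OCc2ccccc2)c1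
F10 | step 10 | (2R,3S)-3-(benzyloxy)-2-[3,4,5-tris(benzyloxy)phenyl]-2,3-dihydro-7H-chromen-7-one (ring-A para-quinone methide) | O=C1C=CC2=C[C@H](OCc3ccccc3)[C@@H](c3cc(OCc4ccccc4)c(OCc4ccccc4)c(OCc4ccccc4)c3)OC2=C1
F11 | step 10 | 3,3',4',5'-tetra-O-benzylrobinetinidol-(4alpha,8)-5,7,3',4',5'-penta-O-benzylgallocatechin (free O7 on the upper unit) | Oc1ccc2c(c1)O[C@H](c1cc(OCc3ccccc3)c(OCc3ccccc3)c(OCc3ccccc3)c1)[C@@H](OCc1ccccc1)[C@@H]2c1c(OCc2ccccc2)cc(OCc2ccccc2)c2c1O[C@H](c1cc(OCc3ccccc3)c(OCc3ccccc3)c(OCc3ccccc3)c1)[C@@H](O)C2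
F12 | step 12 | 4-(benzylthio) analogue of 16, C4 configuration open | C(SC1c2ccc(OCc3ccccc3)cc2O[C@H](c2cc(OCc3ccccc3)c(OCc3ccccc3)c(OCc3ccccc3)c2)[C@H]1OCc1ccccc1)c1ccccc1
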